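The earlier runs and the new flask are simulated for an exercise; scatter was added.

The maple run had 37.1% of its free monomer in chains after 10.0 h and the ash run 14.7% after 10.0 h, both on 0.23 mM of initiator. I had to choose between Monday's recipe and Tuesday's for the longer chains, with the initiator left as it was.

all flasks: initiator 0.23 mM
- ash: free monomer 0.045 M; run made earlier
- maple: free monomer 0.11 M; run made earlier
- Monday's: free monomer 0.069 M; time 15 h
- Tuesday's: free monomer 0.15 M; time 15 h

| run | time / h | monomer in chains / % | free monomer / % |
|---|---|---|---|
| ash | 0.833 | 0.6 | 99.4 |
| ash | 1.33 | 0.9 | 98.9 |
| ash | 2.00 | 2.0 | 97.8 |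
| ash | 3.00 | 3.6 | 96.8 |
| ash | 5.00 | 7.3 | 93.3 |
| ash | 6.00 | 8.9 | 91.5 |
| ash | 10.0 | 14.7 | 84.8 |
| maple | 1.50 | 4.1 | 96.7 |
| maple | 3.00 | 10.8 | 88.6 |
| maple | 5.00 | 19.5 | 80.7 |
| maple | 6.00 | 24.2 | 76.6 |
| maple | 8.00 | 30.7 | 69.4 |
| maple | 10.0 | 37.1 | 62.3 |

(each reading ± 0.3 percentage points)

- the average divides the monomer in chains by the number of chains begun, living and dead together
- the earlier runs do not show the number of chains; that part of a forecast is a guess

* which of the two ends with the longer chains by the average number of monomer units in a chain (chains begun, living or dead) ("neither" if they lie within 10%) (Monday's / Tuesday's / neither)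
* average number of monomer units in a chain (chains begun, living or dead) at the end, Monday's
* average number of monomer units in a chain (chains begun, living or dead) at the end, Tuesday's

From the last reading of each run I took ln([free monomer] charged/[free monomer]) per hour, which gave 0.0165 /h for ash and 0.0473 /h for maple. These two rose as the charge to the power 1.18, so I scaled them to 0.0273 /h for Monday's and 0.0682 /h for Tuesday's.

The runs show no chain count, so I wrote the balance of initiator, the reagent charged in the smaller amount and the limiting reagent of the count, taking one initiator per chain begun. For Monday's this gave 101, my floor length: [monomer in chains] at the end divided by the [initiator] charged, which is the average if every initiator begins a chain. At the same [monomer in chains], any initiator that begins none lifts the average above it. Tuesday's floor came to 418, which is 4.14 times Monday's, so I chose Tuesday's and left the initiator unchanged.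

The forecast also named Tuesday's, with 130 (70 to 400) for Monday's and 470 (200 to 1300) for Tuesday's: “Some initiator is probably wasted, so I go somewhat higher.”

Tuesday's ended at 502 and Monday's at 187, against floors of 418 and 101; each stood above its floor, and Tuesday's was the longer.

    monomer in chains + living end → free monomer + living end, rate k1*[living end] as long as [monomer in chains] is above zero (k = 0.205 /min)
    2 initiator → spent initiator (k = 31.8 /M/min)
    free monomer + initiator → living end + monomer in chains (k = 0.122 /M/min)
    free monomer + living end → monomer in chains + living end, rate k4*[living end]*[free monomer] (k = 7.96 /M/min)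

At the end of Monday's, [living end] of 1.32 × 10⁻⁴ M, two initiator for each [spent initiator] of 4.87 × 10⁻⁵ M, and the 0.0758% of the charged initiator still there came to 0.230 mM, about the charge. In the neighbour of Tuesday's charged with 0.38 M of free monomer, 70.2% stood in chains, a floor length of 1160, and its chains averaged 1340.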